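## Structural features

The target is a hexasubstituted benzene. One carbocyclic aromatic ring carries a benzoyl group at C1 (a benzophenone with an unsubstituted phenyl as second ring), a hydroxyl at C2, prenyl (3-methylbut-2-enyl) chains at C3 and C5, and methoxy groups at C4 and C6. It has no stereocentres and no stereogenic double bonds, so there are no neighbouring stereocentres to relate; the problem is regiochemistry and functional-group tolerance. The fragile parts are the two trisubstituted alkenes, each joined to the ring through a benzylic and allylic CH2 next to a ring oxygen. Acid closes an ortho-prenyl phenol to a 2,2-dimethylchroman or adds HX to the alkene, strong base can remove the CH2 protons, and the electron-rich nucleus is easily oxidised or C-alkylated with loss of aromaticity. The real difficulty is that every ring carbon is substituted and three oxygens must be told apart (one free and hydrogen-bonded to the ketone, two methylated), while Friedel–Crafts prenylation or benzoylation of a phloroglucinol is neither regioselective nor compatible with the alkenes. Once the C2 and C6 oxygens are made equal, a mirror plane runs through C1 and C4: C3–C4–C5 is a methoxy carbon flanked by two identical prenyl carbons, and C2–C1–C6 is an O–C–CH–C–O unit. Read as a masked cyclohexane-1,3,5-trione, the first triad is the methyl enol ether of a symmetric ketone with a prenyl on each alpha carbon and the second is a malonyl unit; the key step joins them through C2–C3 and C5–C6.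

## Logic of the disconnections

20 ⇒ 18 + 19. The O6–CH3 bond is cut. This uncovers the mirror plane through C1 and C4, so everything earlier can be built symmetrically. The forward step must methylate one of two equivalent hydroxyls only; the substrate helps, because after the first methylation the remaining hydroxyl is locked in a hydrogen bond to the ketone.

18 ⇒ 17. The two O–CH2 acetal bonds on O2 and O6 are restored. Free phenols cannot go through an organolithium step, and the acetal oxygens direct that step. The forward demand is acetal cleavage mild enough to leave the prenyl alkenes unprotonated; both acetals sit ortho to the ketone, which makes them labile.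

17 ⇒ 13 + 14. The C1–C(=O) bond is cut as aryl anion plus acyl cation equivalent. C1 is the only unsubstituted ring carbon of 13 and lies between two coordinating acetal oxygens, so the aryllithium 15 is the natural synthon and the acid of a Friedel–Crafts or Fries reaction is avoided. The whole second ring arrives in one stable reagent. The demands are that ring deprotonation outruns deprotonation of the benzylic–allylic CH2 groups and that addition stops at the ketone, which the chelated adduct 16 provides.

13 ⇒ 11 + 12. Two O–CH2 bonds are cut; this is a routine protection whose only demand is O- rather than C-alkylation of an electron-rich resorcinol.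

11 ⇒ 7 + 8. The ring bonds C2–C3 and C5–C6 are cut, so the arene falls into a three-carbon nucleophile (C3–C4–C5 with the O4 methyl already in place) and a three-carbon bis-electrophile (C2–C1–C6). The gain is large: a pentasubstituted benzene with all its carbon substituents and one differentiated oxygen becomes an open-chain enol ether and a commercial diacid chloride. The forward step must acylate both alpha carbons in turn at carbon (through 9, then 10), and the acid released must be kept away from the alkenes. A methyl rather than a silyl enol ether is kept because the methyl must survive as the C4 methoxy group and because it blocks closure through oxygen.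

7 ⇒ 6 ⇒ 4 + 5. The enol ether double bond is traced back to loss of methanol from 6, and the two C–O bonds of 6 to 4 and 5. Direct O-methylation of an enolate would compete with C-methylation, whereas acetal elimination places the methyl on oxygen unambiguously. Because 4 is symmetric, only one constitutional isomer of 7 can form. The demand is acid catalysis too weak to touch the alkenes.

4 ⇒ 1 + 2. The C7–C8 bond of 4 is cut, which makes the molecule symmetric from two cheap five- and eight-carbon pieces. The forward step needs the kinetic, methyl-side enolate 3 and attack at the primary carbon of 2.

## Other disconnections considered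

Alternative 1: The cut is at the two aryl–CH2 bonds at C3 and C5, which a [3,3] shift relates to the O2–C and O6–C bonds of two tertiary allyl ethers.
- Forward step: [4-methoxy-2,6-bis(2-methylbut-3-en-2-yloxy)phenyl](phenyl)methanone A2 would be made from 2,6-dihydroxy-4-methoxybenzophenone A1 by double O-alkylation with a tertiary propargylic halide and semi-hydrogenation. Heating A2 would send each 1,1-dimethylallyl group by aromatic Claisen rearrangement, with allylic inversion, to its only free ortho carbon, giving 2,6-dihydroxy-4-methoxy-3,5-diprenylbenzophenone A3.
- In favour: A3 is identical with 18, so the plan ends with the same step 8. The benzoyl group and the O4 methyl are present from the start, so no late acylation and no protecting groups are needed. The shift is thermal and neutral, and its regiochemistry is fixed by the blocked C1.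
- Against: both hydroxyls of A1 flank the benzoyl group, one is always chelated and both are crowded, so tertiary propargylic electrophiles should alkylate them reluctantly, the second especially. Aryl tertiary-allyl ethers ionise easily with loss of the side chain, and at the temperature of the shift the freed ortho-prenyl phenol can close to a chroman. A1 itself needs an acid-mediated benzoylation of a phloroglucinol ether and a selective methylation.
- Comparison: structurally it decorates a preformed arene, whereas the chosen plan creates the arene and its substitution pattern in one event. Mechanistically the pericyclic step is cleaner than an ionic double acylation and is the better of the two. Its regiocontrol is equal in certainty to the symmetry argument of the chosen plan. On step economy it would be about three steps shorter counted from A1. Its one serious weakness, the ether formation, is comparable in risk to the annulation.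

Alternative 2: The cut is the ring bond between C1 and an oxygenated ortho carbon, which opens the ring to one linear chain.
- Forward step: methyl 2,4-bis(3-methylbut-2-en-1-yl)-3,5,7-trioxo-7-phenylheptanoate A4 would be treated with Mg(OMe)2 in methanol. The methylene between the two ketones nearest the phenyl group attacks the ester carbonyl (Claisen condensation), and the cyclic triketone enolises to 2,4,6-trihydroxy-3,5-diprenylbenzophenone A5.
- In favour: it follows the biosynthetic logic, one C–C bond closes the ring, and the benzoyl group is carried through the ring formation. On that point it is better than the chosen plan, which needs protection and metalation to add it. A5 could reach the target in one double methylation that leaves the chelated hydroxyl, against four steps after the annulation here.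
- Against: A4 is a sensitive polycarbonyl compound with two epimerisable prenylated carbons, and its assembly by polyanion chemistry would take several steps with regiochemical questions of their own. Lactonisation to a pyranone and aldol closures compete with the Claisen mode. A5 leaves three hydroxyls to be differentiated, with O4 flanked by two prenyl groups and a real risk of dearomatising C-methylation, whereas the chosen plan receives the O4 methyl from the ring-forming step.
- Comparison: both ring closures are C-acylations of an enol derivative by a carboxylic acid derivative. The alternative uses a reversible ester condensation under thermodynamic control; the chosen step uses an irreversible acid chloride acylation at low temperature. Overall step counts would be similar. The alternative is stronger after the ring closure and weaker before it.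

Alternative 3: The cuts are the ring bonds C4–C5 and C1–C2, dividing the ring into a C5–C6–C1 unit that carries the benzoyl group and a C2–C3–C4 malonyl unit that carries the C3 prenyl group.
- Forward step: 7-methyl-1-phenyloct-6-ene-1,3-dione A6 (Claisen condensation of 1 with a benzoate ester) would be converted to its enol methyl ether 3-methoxy-7-methyl-1-phenylocta-2,6-dien-1-one A7 and then to the silyl dienol ether [(3-methoxy-7-methyl-1-phenylocta-1,3,6-trien-1-yl)oxy]trimethylsilane A8. A8 would be acylated by 2-(3-methylbut-2-en-1-yl)propanedioyl dichloride A9 first at its gamma carbon and then at its alpha carbon, giving 2,4-dihydroxy-6-methoxy-3,5-diprenylbenzophenone A10. Methylation of the unchelated 4-hydroxyl would finish the synthesis.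
- In favour: the benzoyl group enters with the ring, and the three oxygens emerge already different (a methyl ether, a free hydroxyl and a chelated hydroxyl). The last methylation is therefore directed by an intrinsic difference and not by desymmetrisation. On this point, on convergence, and on the number of steps after ring formation (one against four) it is better than the chosen plan; its longest linear sequence would be about five steps.
- Against: both partners are harder to obtain. A9 must be made from the substituted malonic acid under conditions that release HCl beside an alkene, and it is more hindered and more prone to ketene formation than 8. A7 requires O-methylation of an unsymmetrical diketone at the aliphatic rather than the benzoyl carbonyl, a regiochemical question the symmetric ketone 4 never poses. Closure through oxygen is more open because a silyl group on oxygen is lost easily, unlike a methyl.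
- Comparison: the mechanism belongs to the same family as the chosen step (twofold C-acylation of an enol ether by a malonyl dichloride, six-membered closure, aromatisation). The alternative has the better endgame; the chosen plan has the more available and robust partners and no regiochemical question in its precursor.

Key step: step 4

Assumption: 7 is expected as a mixture of enol ether geometrical isomers; the geometry disappears in step 4, so the mixture is used and the E isomer is drawn. The atom balance of the key step closes (7 + 8 = 11 + 2 HCl), so no structural correction is needed. The endgame uses directed metalation because it forms the aryl–carbonyl bond without acid or light.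

## Route

Step 1
Reactants: 1 6-methylhept-5-en-2-one (sulcatone); 2 1-bromo-3-methylbut-2-ene (prenyl bromide)
Product: 4 2,10-dimethylundeca-2,9-dien-6-one, via lithium enolate 3 (not isolated)
Conditions: LiN(iPr)2 (1.05 equiv), THF, −78 °C; then 2 (1.1 equiv), DMPU, −78 → 0 °C
Reagents that add atoms: 1-bromo-3-methylbut-2-ene, CC(C)=CCBr
Why: Kinetic deprotonation of the methyl ketone at −78 °C gives the less substituted enolate 3, which is C-alkylated by the primary allylic bromide in an SN2 reaction (ketone enolate alkylation); attack at the CH2 of 2 keeps the trisubstituted alkene and makes the ketone symmetric.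

Step 2
Reactants: 4 2,10-dimethylundeca-2,9-dien-6-one; 5 trimethyl orthoformate
Product: 6 6,6-dimethoxy-2,10-dimethylundeca-2,9-diene
Conditions: HC(OMe)3 (3 equiv), MeOH, p-TsOH·H2O (1 mol%), rt; NaOMe quench
Reagents that add atoms: trimethyl orthoformate, COC(OC)OC; methanol, CO (methanol only shuttles methoxy groups, the net donor is the orthoformate)
Why: Acid-catalysed acetalisation driven to completion by the orthoformate as water scavenger; isolated trisubstituted alkenes should not add methanol under a trace of sulfonic acid at room temperature, and the basic quench keeps the acetal intact.

Step 3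
Reactants: 6 6,6-dimethoxy-2,10-dimethylundeca-2,9-diene
Product: 7 (E)-6-methoxy-2,10-dimethylundeca-2,5,9-triene
Conditions: TMSOTf (1.2 equiv), iPr2NEt (1.5 equiv), CH2Cl2, −20 °C → rt; aq. NaHCO3; filtration through basic alumina
Reagents that add atoms: none
Why: The silyl triflate ionises the acetal to an oxocarbenium ion and the hindered amine removes an alpha proton (acetal-to-enol-ether elimination); because 6 is symmetric only one constitutional isomer can form, and the cold, basic medium leaves the prenyl alkenes untouched.

Step 4
Reactants: 7 (E)-6-methoxy-2,10-dimethylundeca-2,5,9-triene; 8 malonyl dichloride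
Product: 11 5-methoxy-4,6-bis(3-methylbut-2-en-1-yl)benzene-1,3-diol, via acyl chloride 9 (not isolated), via cyclohexenedione tautomer 10 (not isolated)
Conditions: 8 (1.05 equiv), 2,6-di-tert-butyl-4-methylpyridine (2.2 equiv), CH2Cl2, −78 → 0 °C; aq. NaHCO3
Reagents that add atoms: malonyl dichloride, O=C(Cl)CC(=O)Cl
Why: The nucleophilic carbon of the enol ether attacks one acyl chloride of 8 to give an oxocarbenium ion, from which the hindered pyridine takes the more accessible proton on the far alpha carbon, so that an enol ether is regenerated on the other side of the methoxy carbon (9). That new enol ether carbon attacks the second acyl chloride in a 6-(enolendo)-exo-trig closure, which forms the only ring, and loss of the proton between the ketone and the oxocarbenium carbon gives the enol ether dione 10. Since 10 keeps a hydrogen on its remaining sp3 prenyl-bearing carbon and a CH2 between the two carbonyls, it should tautomerise irreversibly to the aromatic 11 with the methyl ether retained at the carbon between the prenyl groups. The closest known reaction type is the Effenberger cyclisation of ketone enol ethers with malonyl dichloride, which gives bicyclo[3.3.1]nonanetriones from cyclohexanone enol ethers and phloroglucinol monoethers from open-chain ones. No stereocentre is created: the centres of 9 and 10 and the geometry of 7 are erased on aromatisation. The step needs carbon rather than oxygen to close the ring, and the methyl cap secures this because closure through oxygen would require loss of the methyl group; it needs no regiocontrol because the parent ketone is symmetric. It also needs the acid chloride to react with the enol ether and not with the prenyl alkenes, which holds without a Lewis acid, and the two equivalents of HCl are taken up by a base too hindered to attack 8.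

Step 5
Reactants: 11 5-methoxy-4,6-bis(3-methylbut-2-en-1-yl)benzene-1,3-diol; 12 chloromethyl methyl ether
Product: 13 3-methoxy-1,5-bis(methoxymethoxy)-2,4-bis(3-methylbut-2-en-1-yl)benzene
Conditions: MOMCl (3 equiv), iPr2NEt (4 equiv), CH2Cl2, 0 °C → rt
Reagents that add atoms: chloromethyl methyl ether, COCCl
Why: O-alkylation of both phenols by the hard alkoxymethyl chloride (Williamson-type acetal ether formation); the groups mask the acidic hydroxyls and are strong ortho-directing groups for the next step.

Step 6
Reactants: 13 3-methoxy-1,5-bis(methoxymethoxy)-2,4-bis(3-methylbut-2-en-1-yl)benzene; 14 N-methoxy-N-methylbenzamide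
Product: 17 [4-methoxy-2,6-bis(methoxymethoxy)-3,5-bis(3-methylbut-2-en-1-yl)phenyl](phenyl)methanone, via aryllithium 15 (not isolated), via tetrahedral lithium adduct 16 (not isolated)
Conditions: n-BuLi (1.2 equiv), THF, 0 °C; then 14 (1.3 equiv), −78 → 0 °C; H2O
Reagents that add atoms: N-methoxy-N-methylbenzamide, CON(C)C(=O)c1ccccc1
Why: Directed ortho-metalation: the only ring hydrogen lies between two acetal oxygens that chelate n-BuLi, so its removal should be faster than deprotonation of the prenyl CH2 groups. The aryllithium 15 adds once to the amide (Weinreb ketone synthesis) because the chelated adduct 16 survives until the aqueous quench, and the aryl–carbonyl bond is formed without any acid.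

Step 7
Reactants: 17 [4-methoxy-2,6-bis(methoxymethoxy)-3,5-bis(3-methylbut-2-en-1-yl)phenyl](phenyl)methanone
Product: 18 [2,6-dihydroxy-4-methoxy-3,5-bis(3-methylbut-2-en-1-yl)phenyl](phenyl)methanone
Conditions: 3 M aq. HCl (2 equiv), MeOH, 40 °C; NaHCO3 quench at full conversion
Reagents that add atoms: none
Why: Acid-catalysed methanolysis of the two aryl methoxymethyl acetals; both are ortho to the ketone and cleave readily, so dilute acid at mild temperature should finish before the prenyl alkenes are protonated.

Step 8
Reactants: 18 [2,6-dihydroxy-4-methoxy-3,5-bis(3-methylbut-2-en-1-yl)phenyl](phenyl)methanone; 19 dimethyl sulfate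
Product: 20 [2-hydroxy-4,6-dimethoxy-3,5-bis(3-methylbut-2-en-1-yl)phenyl](phenyl)methanone
Conditions: Me2SO4 (1.05 equiv), K2CO3 (1.5 equiv), acetone, rt → 40 °C
Reagents that add atoms: dimethyl sulfate, COS(=O)(=O)OC
Why: Williamson O-methylation of one of two equivalent phenols; after the first methylation the remaining hydroxyl is held in a strong hydrogen bond to the benzoyl oxygen and is much less acidic and nucleophilic, so one equivalent of the hard methylating agent should stop at the monoether and favour oxygen over ring carbon.

## Compound list

1 | 6-methylhept-5-en-2-one (sulcatone) | CC(=O)CCC=C(C)C | starting material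
2 | 1-bromo-3-methylbut-2-ene (prenyl bromide) | CC(C)=CCBr | starting material
3 | lithium 6-methylhepta-1,5-dien-2-olate (formed in the flask) | [Li+].[O-]C(=C)CCC=C(C)C | intermediate
4 | 2,10-dimethylundeca-2,9-dien-6-one | CC(C)=CCCC(=O)CCC=C(C)C | intermediate
5 | trimethyl orthoformate | COC(OC)OC | starting material
6 | 6,6-dimethoxy-2,10-dimethylundeca-2,9-diene | COC(CCC=C(C)C)(CCC=C(C)C)OC | intermediate
7 | (E)-6-methoxy-2,10-dimethylundeca-2,5,9-triene (the Z isomer formed alongside is equally usable) | CO/C(CCC=C(C)C)=C/CC=C(C)C | intermediate
8 | malonyl dichloride (propanedioyl dichloride) | O=C(Cl)CC(=O)Cl | starting material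
9 | 5-methoxy-9-methyl-4-(3-methylbut-2-en-1-yl)-3-oxodeca-5,8-dienoyl chloride (racemic, enol ether geometry undefined, formed in the flask) | ClC(=O)CC(=O)C(CC=C(C)C)C(OC)=CCC=C(C)C | intermediate
10 | 5-methoxy-4,6-bis(3-methylbut-2-en-1-yl)cyclohex-4-ene-1,3-dione (racemic, formed in the flask) | COC1=C(CC=C(C)C)C(=O)CC(=O)C1CC=C(C)C | intermediate
11 | 5-methoxy-4,6-bis(3-methylbut-2-en-1-yl)benzene-1,3-diol | COc1c(CC=C(C)C)c(O)cc(O)c1CC=C(C)C | intermediate
12 | chloromethyl methyl ether | COCCl | starting material
13 | 3-methoxy-1,5-bis(methoxymethoxy)-2,4-bis(3-methylbut-2-en-1-yl)benzene | COCOc1cc(OCOC)c(CC=C(C)C)c(OC)c1CC=C(C)C | intermediate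
14 | N-methoxy-N-methylbenzamide | CON(C)C(=O)c1ccccc1 | starting material
15 | [4-methoxy-2,6-bis(methoxymethoxy)-3,5-bis(3-methylbut-2-en-1-yl)phenyl]lithium (formed in the flask) | [Li]c1c(OCOC)c(CC=C(C)C)c(OC)c(CC=C(C)C)c1OCOC | intermediate
16 | lithium [4-methoxy-2,6-bis(methoxymethoxy)-3,5-bis(3-methylbut-2-en-1-yl)phenyl][methoxy(methyl)amino]phenylmethanolate (racemic, formed in the flask) | [Li+].[O-]C(c1ccccc1)(N(C)OC)c1c(OCOC)c(CC=C(C)C)c(OC)c(CC=C(C)C)c1OCOC | intermediate
17 | [4-methoxy-2,6-bis(methoxymethoxy)-3,5-bis(3-methylbut-2-en-1-yl)phenyl](phenyl)methanone | COCOc1c(CC=C(C)C)c(OC)c(CC=C(C)C)c(OCOC)c1C(=O)c1ccccc1 | intermediate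
18 | [2,6-dihydroxy-4-methoxy-3,5-bis(3-methylbut-2-en-1-yl)phenyl](phenyl)methanone | COc1c(CC=C(C)C)c(O)c(C(=O)c2ccccc2)c(O)c1CC=C(C)C | intermediate
19 | dimethyl sulfate | COS(=O)(=O)OC | starting material
20 | [2-hydroxy-4,6-dimethoxy-3,5-bis(3-methylbut-2-en-1-yl)phenyl](phenyl)methanone | COc1c(CC=C(C)C)c(O)c(C(=O)c2ccccc2)c(OC)c1CC=C(C)C | target

## Step count and least certain steps

Total: 8 steps. Longest linear sequence: 8 steps (1 → 20); 2, 5, 8, 12, 14 and 19 are commercial.

Step 4 (key step). The most likely failure is stalling after the first acylation, so that the acid chloride of 9 is consumed by intermolecular acylation or by ketene formation and oligomerisation. The second risk is HCl escaping the scavenger, adding to the prenyl alkenes or closing a chroman onto the new phenol. The fallback abandons ring construction and builds the same pattern on a preformed symmetric ring by three successive directed metalations. It sets out from 2, 12, 14 and 19 with a new commercial ring source and comes back to the route at 20. Benzene-1,3,5-triol F1 would be converted with 12 (NaH, DMF) into 1,3,5-tris(methoxymethoxy)benzene F2. Lithiation (n-BuLi, THF, 0 °C) and alkylation with 2 in the presence of CuBr·SMe2 would give 1,3,5-tris(methoxymethoxy)-2-(3-methylbut-2-en-1-yl)benzene F3. Repeating the operation would give 1,3,5-tris(methoxymethoxy)-2,4-bis(3-methylbut-2-en-1-yl)benzene F4. Lithiation of the last ring hydrogen and addition to 14 would give [2,4,6-tris(methoxymethoxy)-3,5-bis(3-methylbut-2-en-1-yl)phenyl](phenyl)methanone F5. Acid methanolysis as in step 7 would give phenyl[2,4,6-trihydroxy-3,5-bis(3-methylbut-2-en-1-yl)phenyl]methanone F6 (identical with A5). Two equivalents of 19 with K2CO3 in acetone should then methylate O4 and one ortho hydroxyl, leaving the chelated one, to reach 20.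

Step 6. The most likely failure is competing removal of a benzylic–allylic proton from a prenyl CH2 by n-BuLi, leading to alkene migration or side-chain acylation. Slow addition of the doubly ortho-substituted aryllithium to the amide, with simple proton return on quench, is the second risk. The fallback replaces the organometallic bond formation by an acyl shift from oxygen to carbon; it sets out from 11 and returns at 18. 11 would be esterified with benzoyl chloride (pyridine, catalytic DMAP, CH2Cl2) to 5-methoxy-4,6-bis(3-methylbut-2-en-1-yl)-1,3-phenylene dibenzoate F7. Irradiation at 254 nm in degassed cyclohexane (photo-Fries rearrangement) should move one benzoyl group to the only free ring carbon, giving 2-benzoyl-3-hydroxy-5-methoxy-4,6-bis(3-methylbut-2-en-1-yl)phenyl benzoate F8; the second ester has no free ortho or para position. Methanolysis of that ester (K2CO3, MeOH) would give 18.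

Step 7. The most likely failure is protonation of a prenyl alkene during acetal cleavage, with capture of the tertiary cation by the adjacent freed hydroxyl (chroman closure) or by chloride or methanol. The fallback changes the protecting group to one removed by fluoride under basic conditions; it sets out from 11 and returns at 18. 11 would be alkylated with 2-(trimethylsilyl)ethoxymethyl chloride (iPr2NEt, CH2Cl2) to 3-methoxy-2,4-bis(3-methylbut-2-en-1-yl)-1,5-bis{[2-(trimethylsilyl)ethoxy]methoxy}benzene F9. Lithiation and addition to 14 as in step 6 would give [4-methoxy-3,5-bis(3-methylbut-2-en-1-yl)-2,6-bis{[2-(trimethylsilyl)ethoxy]methoxy}phenyl](phenyl)methanone F10. Bu4NF in THF/DMPU at 50 °C would then release 18 without any acid.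

Step 1. The most likely failure is proton exchange between enolate 3 and the product ketone during alkylation, leading to double alkylation and alkylation at the internal alpha carbon. The fallback alkylates a doubly activated acetone equivalent in both directions; it sets out from 2 and returns at 4. Dimethyl 3-oxopentanedioate F11 would be alkylated once on each activated carbon with 2 (K2CO3, acetone) to dimethyl 3-oxo-2,4-bis(3-methylbut-2-en-1-yl)pentanedioate F12, a mixture of diastereomers whose centres are lost in the next operation. Saponification (aq. KOH) and decarboxylation on gentle acidification and warming would give 4.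

## Further compounds

F1 | step 4 | benzene-1,3,5-triol | Oc1cc(O)cc(O)c1
F2 | step 4 | 1,3,5-tris(methoxymethoxy)benzene | COCOc1cc(OCOC)cc(OCOC)c1
F3 | step 4 | 1,3,5-tris(methoxymethoxy)-2-(3-methylbut-2-en-1-yl)benzene | COCOc1cc(OCOC)c(CC=C(C)C)c(OCOC)c1
F4 | step 4 | 1,3,5-tris(methoxymethoxy)-2,4-bis(3-methylbut-2-en-1-yl)benzene | COCOc1cc(OCOC)c(CC=C(C)C)c(OCOC)c1CC=C(C)C
F5 | step 4 | [2,4,6-tris(methoxymethoxy)-3,5-bis(3-methylbut-2-en-1-yl)phenyl](phenyl)methanone | COCOc1c(CC=C(C)C)c(OCOC)c(CC=C(C)C)c(OCOC)c1C(=O)c1ccccc1
F6 | step 4 | phenyl[2,4,6-trihydroxy-3,5-bis(3-methylbut-2-en-1-yl)phenyl]methanone | O=C(c1ccccc1)c1c(O)c(CC=C(C)C)c(O)c(CC=C(C)C)c1O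
F7 | step 6 | 5-methoxy-4,6-bis(3-methylbut-2-en-1-yl)-1,3-phenylene dibenzoate | COc1c(CC=C(C)C)c(OC(=O)c2ccccc2)cc(OC(=O)c2ccccc2)c1CC=C(C)C
F8 | step 6 | 2-benzoyl-3-hydroxy-5-methoxy-4,6-bis(3-methylbut-2-en-1-yl)phenyl benzoate | COc1c(CC=C(C)C)c(O)c(C(=O)c2ccccc2)c(OC(=O)c2ccccc2)c1CC=C(C)C
F9 | step 7 | 3-methoxy-2,4-bis(3-methylbut-2-en-1-yl)-1,5-bis{[2-(trimethylsilyl)ethoxy]methoxy}benzene | COc1c(CC=C(C)C)c(OCOCC[Si](C)(C)C)cc(OCOCC[Si](C)(C)C)c1CC=C(C)C
F10 | step 7 | [4-methoxy-3,5-bis(3-methylbut-2-en-1-yl)-2,6-bis{[2-(trimethylsilyl)ethoxy]methoxy}phenyl](phenyl)methanone | COc1c(CC=C(C)C)c(OCOCC[Si](C)(C)C)c(C(=O)c2ccccc2)c(OCOCC[Si](C)(C)C)c1CC=C(C)C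
F11 | step 1 | dimethyl 3-oxopentanedioate | COC(=O)CC(=O)CC(=O)OC
F12 | step 1 | dimethyl 3-oxo-2,4-bis(3-methylbut-2-en-1-yl)pentanedioate | COC(=O)C(CC=C(C)C)C(=O)C(CC=C(C)C)C(=O)OC
A1 | alternative 1 | (2,6-dihydroxy-4-methoxyphenyl)(phenyl)methanone | COc1cc(O)c(C(=O)c2ccccc2)c(O)c1
A2 | alternative 1 | [4-methoxy-2,6-bis(2-methylbut-3-en-2-yloxy)phenyl](phenyl)methanone | COc1cc(OC(C)(C)C=C)c(C(=O)c2ccccc2)c(OC(C)(C)C=C)c1
A3 | alternative 1 | [2,6-dihydroxy-4-methoxy-3,5-bis(3-methylbut-2-en-1-yl)phenyl](phenyl)methanone | COc1c(CC=C(C)C)c(O)c(C(=O)c2ccccc2)c(O)c1CC=C(C)C
A4 | alternative 2 | methyl 2,4-bis(3-methylbut-2-en-1-yl)-3,5,7-trioxo-7-phenylheptanoate | COC(=O)C(CC=C(C)C)C(=O)C(CC=C(C)C)C(=O)CC(=O)c1ccccc1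
A5 | alternative 2 | phenyl[2,4,6-trihydroxy-3,5-bis(3-methylbut-2-en-1-yl)phenyl]methanone | O=C(c1ccccc1)c1c(O)c(CC=C(C)C)c(O)c(CC=C(C)C)c1O
A6 | alternative 3 | 7-methyl-1-phenyloct-6-ene-1,3-dione | CC(C)=CCCC(=O)CC(=O)c1ccccc1
A7 | alternative 3 | 3-methoxy-7-methyl-1-phenylocta-2,6-dien-1-one | COC(CCC=C(C)C)=CC(=O)c1ccccc1
A8 | alternative 3 | [(3-methoxy-7-methyl-1-phenylocta-1,3,6-trien-1-yl)oxy]trimethylsilane | COC(=CCC=C(C)C)C=C(O[Si](C)(C)C)c1ccccc1
A9 | alternative 3 | 2-(3-methylbut-2-en-1-yl)propanedioyl dichloride | CC(C)=CCC(C(=O)Cl)C(=O)Cl
A10 | alternative 3 | [2,4-dihydroxy-6-methoxy-3,5-bis(3-methylbut-2-en-1-yl)phenyl](phenyl)methanone | COc1c(CC=C(C)C)c(O)c(CC=C(C)C)c(O)c1C(=O)c1ccccc1
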